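I decided to reckon the end state of these flasks and leave the clock aside.

in all of them: Z 0.020 M
- midnight: E 0.55 equiv; run made earlier
- spring: E 2.2 equiv; run made earlier
- eta: E 1.50 equiv; time 8.0 d
- epsilon: E 0.800 equiv; time 8.0 d
- zeta: E 0.500 equiv; time 8.0 d

| run | time / d | J / % | D / % |
|---|---|---|---|
| midnight | 1.25 | 5 | 26 |
| midnight | 3.00 | 9 | 31 |
| midnight | 4.00 | 8 | 31 |
| midnight | 6.00 | 11 | 32 |
| spring | 0.625 | 18 | 35 |
| spring | 2.08 | 30 | 30 |
| spring | 4.00 | 30 | 22 |
| spring | 6.00 | 30 | 24 |

(scatter of a reading: 1.5 percentage points)

- which of these holds the largest part of the Z at the end of eta (Z / Q / D / J)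
- which of these holds the largest part of the Z at the end of epsilon (Z / Q / D / J)
- which of these holds the largest part of the Z at the end of zeta (Z / Q / D / J)
- amount of J at the end of epsilon, in percent of the Z charged



I first asked which given number had to be known well. Time hardly did: J in spring read 30%, 30% and 30% from 2.08 d to 6.00 d, and J in midnight read 9%, 8% and 11% from 3.00 d to 6.00 d, against a scatter of 1.5 percentage points. Z was charged at 0.020 M in every flask, so no run tests it. The equivalents of E did matter: at the last reading J stood at 30% in spring, higher than the 11% in midnight. E looked like the limiting reagent in midnight, where the last reading put 0.540 equiv of E on D and J, against 0.55 equiv charged.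

So I took u, the equivalents charged, as the equivalents taken up, with Z as exp(−u) of the charge and D as u times Z. J is then u squared times Z times the spread, J times Z over D squared. From midnight's last three readings, with means J 9.33%, D 31.3% and Z by difference 59.3%, where I counted the unread Q as nothing, the spread read 0.564. For spring it gave J 30.2% against 30% read. For epsilon I reckoned Z 44.9% and J 16.2%.

The forecast, seeing “reversible exchange against released ligand”, named D for eta, Z for epsilon and Z for zeta, with J at 14.5% in epsilon, below my figure.

The flasks gave D for eta, Z for epsilon and Z for zeta, with J at 15.2% in epsilon.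

    2 E → G (k = 0.0640 M⁻¹ h⁻¹)
    Z + E ⇌ L + D (K = 0.790, k = 1.80 M⁻¹ h⁻¹)
    J + E ⇌ L + Q (K = 1.50, k = 1.50 M⁻¹ h⁻¹)
    L → X (k = 1.20 h⁻¹)
    D + E ⇌ L + J (K = 0.390, k = 1.90 M⁻¹ h⁻¹)

Epsilon's own amounts give a spread of 0.563. In a flask like epsilon with 1.40 equiv, the rule gave J 27.3%, and that flask holds 26.5%. In epsilon, L has a half-life of 0.58 h by its turning into X alone, far shorter than the 0.95 d of D by the forward step D + E to L + J alone with the other concentrations as charged, and the run back from L + J changes J very little. By 4.00 d that forward step in epsilon has 95% of its turnover behind it.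

(The numbers in the tables are simulated with made-up constants; scatter was added.)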